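The earlier runs and the new flask were computed for an exercise; the scatter is artificial.

Time in this flask splits into two clocks. Solid substrate goes into solution and meets partner at constant temperature, and intermediate A first climbs, then fades. I read both clocks from the earlier runs, mainly epsilon and delta, which carry the flask's 1.05 equiv of partner.

| flask | solid substrate | partner | remark | time |
|---|---|---|---|---|
| epsilon | 0.20 M | 1.05 equiv | run made earlier |  |
| delta | 0.45 M | 1.05 equiv | run made earlier |  |
| gamma | 0.30 M | 1.6 equiv | run made earlier |  |
| flask | 0.30 M | 1.05 equiv |  | 8.0 min |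

- epsilon (time / min: intermediate A / %, target / %): 0.200: 8.9, 0.1; 0.417: 18.5, 0.9; 0.667: 21.0, 1.1; 1.33: 18.3, 2.7; 2.50: 14.7, 4.6; 5.00: 7.8, 6.6; 10.0: 3.3, 8.4
- delta (time / min: intermediate A / %, target / %): 0.200: 6.7, 0; 0.417: 14.5, 0.9; 0.667: 20.6, 1.8; 1.33: 22.3, 2.8; 2.50: 16.9, 5.3; 5.00: 8.9, 7.8; 10.0: 3.0, 9.2
- gamma (time / min: intermediate A / %, target / %): 0.200: 10.3, 0.8; 0.500: 25.7, 1.6; 1.33: 25.0, 3.3; 4.00: 11.3, 7.5; 10.0: 2.4, 9.8

(scatter of a reading: 0.3 percentage points)

- time, not beyond 8.0 min, at which the flask holds most intermediate A
- the amount of intermediate A, in percent of the solid substrate charged, at that time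
- the first time at which intermediate A reaches 6.9%, in the same percent, in min

The fast clock is the rise. The highest readings of epsilon and delta average 21.6%, and at the mean slope of their first readings that amount fills in 0.555 min.

The slow clock is the tail. I call κ the tail constant, the fraction of intermediate A lost per minute once the curve has broken (an apparent first-order rate constant). Read between 2.50 min and 10.0 min and averaged over both runs, κ = 0.215 min⁻¹. Gamma, with 1.6 equiv, reads a faster 0.258 min⁻¹ between 4.00 min and 10.0 min, so I use κ for 1.05 equiv of partner.

The lifetime 1/κ, 4.65 min, is 8.38 times the filling time. From the highest readings I expect a top in the flask near 21.6%, and from κ a later half-life of 3.22 min.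

The forecast says 23.5% at 0.63 min, with the level reached at 0.17 min, on the ground that “A forms at a near-constant rate until the solid is gone, then simply decays”. Its top stands above mine.

The flask peaks at 0.787 min with 22.9%, and reaches the level at 0.177 min.

    starting material + partner ⇌ intermediate A (K = 4.90 L mol⁻¹, k = 0.210 L mol⁻¹ s⁻¹)
    starting material + partner ⇌ intermediate B (K = 0.360 L mol⁻¹, k = 0.170 L mol⁻¹ s⁻¹)
    starting material + partner ⇌ intermediate C (K = 6.40 L mol⁻¹, k = 0.320 L mol⁻¹ s⁻¹)
    intermediate B → target (k = 0.0220 s⁻¹)
    intermediate C → decomposed reagent (k = 0.0120 s⁻¹)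
    starting material + target ⇌ idle adduct, settled at all times (K = 2.20 L mol⁻¹)
    solid substrate ⇌ starting material, rate k7*(cs7 - [starting material]) while solid is left; crystals form when [starting material] > cs7 (solubility = 0.200 M, k = 0.0700 s⁻¹)

At the best time the flask holds 0% solid substrate and 36.9% starting material. Applied to the flask, κ carries intermediate A from 10.4% at 4.00 min to 4.40% at 8.00 min, and the flask holds 4.15%. In a neighbour charged with 2.60 equiv of partner, κ applied over the whole 8.0 min takes its best of 32.6% down to 5.84%, but that neighbour ends with 3.05%.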